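**Retrosynthetic overview**
1. Feature: ring A, the chlorophenol arene that carries the ketone, is pentasubstituted. Two neighbouring ring-A carbons bear the ketal carbon C-k and the quaternary diaryl carbon C-q, which one oxygen ties into dihydrofuran ring C, so C-k–O–C-q is a dipropargyl ether in disguise.
2. Key disconnection: the three ring-A bonds that join the alkyne units are cut. This opens ring A, ring C and a temporary oxasilole at once and leads to triyne ketal 25 (ethynyl on C-q, alkynyl on C-k, silicon-tethered ethyne).
3. 25 comes from ketal exchange (dioxine ring D) between ethynyl carbinol 13 and alkynyl ketal 24. 13 comes from silyloxy tetralone 11, whose ring F is built by a Haworth sequence on arene E; one asymmetric transfer hydrogenation is the only source of chirality.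
4. After the key step: C–Si to C–OH, ortho chlorination and Barbier closure of ring B. Both cyclohexanone rings are then dehydrogenated and epoxidized together, and only the ring-F ketone is reduced and inverted.
5. Ring order: E (bought) → F → D → A + C (+ oxasilole, later removed) → B → the two oxiranes.

Key step: step 18

Remark on labels: ring A = chlorophenol arene bearing the ketone, ring B = epoxyketone ring, ring C = dihydrofuran, ring D = 1,3-dioxine, ring E = the other chlorophenol arene, ring F = epoxycarbinol ring; C-k = ketal carbon, C-q = quaternary diaryl carbon, C-c = carbinol carbon.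
Assumption: the carbinol formed in step 25 arises as a mixture of epimers and is drawn without configuration, since step 27 removes this centre.

Step 1
Reactants: 1 3-chloro-4-methoxyphenol; 2 succinic anhydride
Product: 3 4-(4-chloro-2-hydroxy-5-methoxyphenyl)-4-oxobutanoic acid
Conditions: AlCl3 (3.5 equiv), ClCH2CH2Cl, 0 to 60 °C; aq. HCl
Reagents that add atoms: none
Why: Friedel–Crafts acylation at the only open position that is both ortho to the phenol and para to chlorine, with the chelated ortho-hydroxyaryl ketone as the stable product.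

Step 2
Reactants: 3 4-(4-chloro-2-hydroxy-5-methoxyphenyl)-4-oxobutanoic acid
Product: 4 4-(4-chloro-2-hydroxy-5-methoxyphenyl)butanoic acid
Conditions: Et3SiH (2.5 equiv), CF3CO2H, rt to 50 °C
Reagents that add atoms: none
Why: Ionic hydrogenation takes the electron-rich aryl ketone to the methylene stage through the benzylic cation, spares the aryl chloride and the acid, and removes the deactivating acyl group before ring closure (Haworth sequence).

Step 3
Reactants: 4 4-(4-chloro-2-hydroxy-5-methoxyphenyl)butanoic acid
Product: 5 7-chloro-5-hydroxy-8-methoxy-3,4-dihydronaphthalen-1(2H)-one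
Conditions: polyphosphoric acid, 85 °C
Reagents that add atoms: none
Why: Intramolecular Friedel–Crafts acylation at the single open ortho position, which the neighbouring methoxy group activates, closes six-membered ring F.

Step 4
Reactants: 5 7-chloro-5-hydroxy-8-methoxy-3,4-dihydronaphthalen-1(2H)-one
Product: 6 7-chloro-5,8-dihydroxy-3,4-dihydronaphthalen-1(2H)-one
Conditions: BCl3 (2.2 equiv), CH2Cl2, −78 to 0 °C; water
Reagents that add atoms: none
Why: Chelation-assisted aryl methyl ether cleavage, in which boron is held between the ketone and the peri methoxy oxygen and chloride takes the methyl group.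

Step 5
Reactants: 6 7-chloro-5,8-dihydroxy-3,4-dihydronaphthalen-1(2H)-one
Product: 7 7-chloro-5,8-bis(methoxymethoxy)-3,4-dihydronaphthalen-1(2H)-one
Conditions: MOMCl (3 equiv), i-Pr2NEt (4 equiv), CH2Cl2, 0 to 40 °C
Reagents that add atoms: chloromethyl methyl ether, COCCl
Why: O-alkylation of both phenols (the chelated one needs the excess and the warming); MOM survives Grignard reagent, fluoride, SmI2 and base and leaves under mild acid.

Step 6
Reactants: 7 7-chloro-5,8-bis(methoxymethoxy)-3,4-dihydronaphthalen-1(2H)-one
Product: 8 (1S)-7-chloro-5,8-bis(methoxymethoxy)-1,2,3,4-tetrahydronaphthalen-1-ol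
Conditions: RuCl[(S,S)-TsDPEN](p-cymene) (1 mol %), HCO2H/Et3N 5:2, 40 °C
Reagents that add atoms: none
Why: Noyori asymmetric transfer hydrogenation, in which the (S,S) catalyst tells aryl from alkyl flank and should give the S carbinol as with 1-tetralone, sets the one stereocentre from which all others derive.

Step 7
Reactants: 8 (1S)-7-chloro-5,8-bis(methoxymethoxy)-1,2,3,4-tetrahydronaphthalen-1-ol
Product: 9 tert-butyldimethylsilyl ether of 8 (1S)
Conditions: TBSOTf, 2,6-lutidine, CH2Cl2, −78 to 0 °C
Reagents that add atoms: tert-butyldimethylsilyl triflate, CC(C)(C)[Si](C)(C)OS(=O)(=O)C(F)(F)F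
Why: Silyl ether formation with the reactive triflate overcomes the peri hindrance and installs the bulky group that later steers the acetylide addition.

Step 8
Reactants: 9 tert-butyldimethylsilyl ether of 8
Product: 10 (4S)-4-[(tert-butyldimethylsilyl)oxy]-6-chloro-5,8-bis(methoxymethoxy)-3,4-dihydronaphthalen-1(2H)-one
Conditions: Rh2(cap)4 (cap = caprolactamate, 1 mol %), t-BuOOH (70% aq., 6 equiv), NaHCO3, ClCH2CH2Cl, 40 °C
Reagents that add atoms: tert-butyl hydroperoxide, CC(C)(C)OO
Why: Catalytic benzylic C–H oxidation (peroxyl radical abstraction, mixed peroxide, ketone) should pick the CH2 group, whose pseudoaxial C–H is aligned with the arene π system, over the carbinol C–H, which is pseudoequatorial, poorly aligned and shielded because the peri MOM ether forces the silyloxy group pseudoaxial.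

Step 9
Reactants: 10 (4S)-4-[(tert-butyldimethylsilyl)oxy]-6-chloro-5,8-bis(methoxymethoxy)-3,4-dihydronaphthalen-1(2H)-one
Product: 11 (4S)-4-[(tert-butyldimethylsilyl)oxy]-6-chloro-8-hydroxy-5-(methoxymethoxy)-3,4-dihydronaphthalen-1(2H)-one
Conditions: MgBr2·OEt2 (3 equiv), Et2O/CH2Cl2, 0 °C to rt; water
Reagents that add atoms: none
Why: Chelation-controlled acetal cleavage, in which magnesium sits between the ketone oxygen and the peri aryl oxygen so that bromide attacks only that MOM group, while the other MOM ether and the silyl ether lack such an anchor.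

Step 10
Reactants: 11 (4S)-4-[(tert-butyldimethylsilyl)oxy]-6-chloro-8-hydroxy-5-(methoxymethoxy)-3,4-dihydronaphthalen-1(2H)-one; 12 ethynylmagnesium bromide
Product: 13 (1S,4S)-4-[(tert-butyldimethylsilyl)oxy]-6-chloro-1-ethynyl-5-(methoxymethoxy)-1,2,3,4-tetrahydronaphthalene-1,8-diol (ethynyl trans to the silyloxy group)
Conditions: 12 (5 equiv), LaCl3·2LiCl (0.3 equiv), THF, −20 to 0 °C; aq. NH4Cl
Reagents that add atoms: none
Why: 1,2-Addition of an alkynyl Grignard reagent (the first equivalent forms the magnesium phenolate), in which the pseudoaxial silyloxy group fixes the half-chair and the small nucleophile enters pseudoaxially on the opposite face, sets C-q with ethynyl trans to the silyloxy group.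

Step 11
Reactants: 14 4-methoxybenzyl alcohol; 15 methyl acrylate
Product: 16 methyl 3-[(4-methoxybenzyl)oxy]propanoate
Conditions: KOt-Bu (5 mol %), THF, 0 °C to rt
Reagents that add atoms: none
Why: Base-catalysed oxa-Michael addition of a primary benzylic alkoxide to an acrylate.

Step 12
Reactants: 16 methyl 3-[(4-methoxybenzyl)oxy]propanoate
Product: 17 N-methoxy-3-[(4-methoxybenzyl)oxy]-N-methylpropanamide
Conditions: MeNH(OMe)·HCl (1.5 equiv), i-PrMgCl (3 equiv), THF, −20 °C
Reagents that add atoms: N,O-dimethylhydroxylamine hydrochloride, CNOC.Cl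
Why: Aminolysis of the ester by the magnesium amide gives the Weinreb amide at a temperature too low for β-elimination of the alkoxy group.

Step 13
Reactants: 17 N-methoxy-3-[(4-methoxybenzyl)oxy]-N-methylpropanamide; 18 propargyl alcohol
Product: 20 6-hydroxy-1-[(4-methoxybenzyl)oxy]hex-4-yn-3-one, via dilithiated propargyl alcohol 19 (not isolated)
Conditions: 18 (1.5 equiv), n-BuLi (3 equiv), THF, −78 °C; then 17, −78 to −20 °C; aq. NH4Cl
Reagents that add atoms: none
Why: Weinreb ketone synthesis, in which the acetylide end of the dianion adds once and the chelated tetrahedral intermediate holds until the quench, gives the ynone without a protecting group.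

Step 14
Reactants: 20 6-hydroxy-1-[(4-methoxybenzyl)oxy]hex-4-yn-3-one
Product: 21 4,4-dimethoxy-6-[(4-methoxybenzyl)oxy]hex-2-yn-1-ol
Conditions: HC(OMe)3 (3 equiv), p-TsOH (2 mol %), MeOH, rt
Reagents that add atoms: trimethyl orthoformate, COC(OC)OC
Why: Acid-catalysed ketalization with orthoformate as water scavenger removes the Michael acceptor at this stage, since a free ynone would take up the phenol of 13 by conjugate addition instead of forming a ketal.

Step 15
Reactants: 22 dichlorodiisopropylsilane; 12 ethynylmagnesium bromide
Product: 23 chloro(ethynyl)diisopropylsilane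
Conditions: 12 (1.0 equiv), THF, 0 °C to rt; distillation
Reagents that add atoms: none
Why: Nucleophilic substitution at silicon, where the two isopropyl groups slow the second substitution enough for monoalkynylation with one equivalent.

Step 16
Reactants: 21 4,4-dimethoxy-6-[(4-methoxybenzyl)oxy]hex-2-yn-1-ol; 23 chloro(ethynyl)diisopropylsilane
Product: 24 {[4,4-dimethoxy-6-(4-methoxybenzyloxy)hex-2-yn-1-yl]oxy}(ethynyl)diisopropylsilane
Conditions: imidazole, CH2Cl2, 0 °C to rt
Reagents that add atoms: none
Why: Silyl ether formation under basic conditions that the ketal tolerates attaches the tether before the fragment union, so that it also protects the propargylic alcohol.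

Step 17
Reactants: 13 ethynyl carbinol (1S,4S); 24 silicon-tethered alkynyl dimethyl ketal
Product: 25 triyne ketal: 4H-1,3-benzodioxine (ring D) peri-fused to ring F; C-k (R) bears the alkynyl chain C≡C–CH2–O–Si(i-Pr)2–C≡CH and CH2CH2OPMB, C-q (S) bears ethynyl, the two alkynes cis, OTBS on C-c (S) cis to the bridging oxygen
Conditions: PPTS (0.2 equiv), 5 Å molecular sieves, toluene, 60 °C
Reagents that add atoms: none
Why: Transketalization under thermodynamic control (methanol trapped by the sieves) closes ring D and sets C-k by equilibration through the alkynyl oxocarbenium ion, the slim alkynyl group taking the axial site cis to the axial ethynyl group and the CH2CH2OPMB chain the equatorial one, while the electron-poor terminal ethynyl group slows ionization of the tertiary alcohol.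

Step 18
Reactants: 25 triyne ketal
Product: 26 silicon-bridged arene cycloadduct: ring A fused to ring C and to a 1,1-diisopropyl-1,3-dihydrobenzoxasilole; C-k (R), C-q (S) and C-c (S) as in 25
Conditions: RhCl(PPh3)3 (10 mol %), degassed toluene (0.005 M), 80 °C
Reagents that add atoms: none
Why: This is the known intramolecular (2+2+2) alkyne cyclotrimerization of a triyne with a temporary silicon tether: monovalent rhodium binds the ethynyl group on C-q and the alkynyl group on C-k, which stand cis and 1,3-diaxial on ring D, and oxidative cyclization joins their inner carbons to a rhodacyclopentadiene of trivalent rhodium. That bond closes five-membered ring C in the classic 1,6-diyne mode, then the silicon-bound ethyne inserts intramolecularly and reductive elimination forms the other two C–C bonds, which close benzene ring A and, through the CH2–O–Si chain, the five-membered oxasilole. No stereocentre is created, and C-k and C-q become the bridgeheads of the 2,8-dioxabicyclo[3.2.1]octane core with their configurations unchanged. Regiochemistry is fixed by the three-atom tether, which puts silicon (the future phenol oxygen) next to the CH2O-bearing carbon (the future ketone carbon) and leaves the two CH positions where the chlorine and the last hydrogen of ring A belong. Chemoselectivity over alkyne dimerization rests on all three alkynes sitting in one molecule and on high dilution, and only the cis ketal can react, so any trans isomer carried along is left behind. The aryl chloride, the silyl ethers, the acetals and the PMB ether are inert to RhCl(PPh3)3 under these conditions.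

Step 19
Reactants: 26 silicon-bridged arene cycloadduct
Product: 27 ring-A phenol with ortho CH2OH (salicyl alcohol), rest as in 26
Conditions: 30% H2O2, KF, KHCO3, THF/MeOH 1:1, 45 °C
Reagents that add atoms: hydrogen peroxide, OO
Why: Tamao–Fleming oxidation, in which the fluoride-activated alkoxy(aryl)silane takes up hydroperoxide and the aryl group migrates from silicon to oxygen at the same carbon, frees phenol and benzylic alcohol after hydrolysis while KF/KHCO3 leaves the hindered secondary silyl ether in place.

Step 20
Reactants: 27 salicyl alcohol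
Product: 28 salicyl alcohol chlorinated ortho to the phenol on ring A
Conditions: N-chlorosuccinimide (1.05 equiv), MeCN, 0 °C
Reagents that add atoms: N-chlorosuccinimide, O=C1CCC(=O)N1Cl
Why: Electrophilic aromatic chlorination can only strike the one remaining ortho carbon, because the free phenol makes ring A by far the most electron-rich arene and its para and other ortho positions are substituted.

Step 21
Reactants: 28 chlorinated salicyl alcohol
Product: 29 3-chlorosalicylaldehyde of ring A
Conditions: MnO2 (20 equiv), CH2Cl2, rt
Reagents that add atoms: none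
Why: Selective MnO2 oxidation of the benzylic alcohol stops at the hydrogen-bonded salicylaldehyde.

Step 22
Reactants: 29 chlorosalicylaldehyde
Product: 30 aryl tert-butyldimethylsilyl ether of 29
Conditions: TBSOTf, 2,6-lutidine, CH2Cl2, 0 °C
Reagents that add atoms: tert-butyldimethylsilyl triflate, CC(C)(C)[Si](C)(C)OS(=O)(=O)C(F)(F)F
Why: Silylation removes the acidic proton that would quench the organosamarium species in step 25.

Step 23
Reactants: 30 silyl-protected aldehyde
Product: 31 primary alcohol (CH2CH2OH on C-k)
Conditions: DDQ (1.3 equiv), CH2Cl2/pH 7 buffer 10:1, 0 °C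
Reagents that add atoms: none
Why: Oxidative PMB cleavage (hydride abstraction from the electron-rich benzyl ether, then hydrolysis) leaves the silyl ethers, MOM ether, ketal and aldehyde untouched.

Step 24
Reactants: 31 primary alcohol
Product: 32 primary iodide (CH2CH2I on C-k)
Conditions: I2, PPh3, imidazole, THF, 0 °C
Reagents that add atoms: iodine, [I][I]
Why: Appel-type iodination by SN2 displacement of the alkoxyphosphonium ion at the primary carbon.

Step 25
Reactants: 32 primary iodide
Product: 33 ring-B carbinol (ring B closed, new secondary benzylic alcohol as a mixture of epimers)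
Conditions: SmI2 (3 equiv), NiI2 (2 mol %), THF, 0 °C, slow addition of 32 (final 0.005 M)
Reagents that add atoms: none
Why: Intramolecular samarium Barbier reaction, in which divalent samarium with nickel catalysis reduces the iodide ahead of the aldehyde to an organosamarium species that adds to the neighbouring aldehyde, closes six-membered ring B, with dilution holding back pinacol coupling and the new configuration being erased in step 27.

Step 26
Reactants: 33 ring-B carbinol
Product: 34 triol (ring-A phenol, ring-B carbinol, ring-F carbinol)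
Conditions: TBAF (3.5 equiv), THF, 0 °C to rt
Reagents that add atoms: none
Why: Fluoride cleaves both silyl ethers, also if the aryl silyl group has migrated to the new alkoxide.

Step 27
Reactants: 34 triol
Product: 35 diketone (ring-B and ring-F ketones, free ring-A phenol, MOM on ring E)
Conditions: Dess–Martin periodinane (3 equiv), NaHCO3, CH2Cl2, 0 °C to rt
Reagents that add atoms: none
Why: Dess–Martin oxidation converts both secondary benzylic alcohols in one operation, and the hindered chlorinated phenol ends up hydrogen-bonded to the new ketone.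

Step 28
Reactants: 35 diketone
Product: 36 bis-enone
Conditions: DDQ (5 equiv), 1,4-dioxane, 100 °C
Reagents that add atoms: none
Why: Twofold DDQ dehydrogenation of 4,4-disubstituted 1-tetralones (enol, then hydride abstraction at the β-carbon) is a known way to naphthalen-1(4H)-ones, which here cannot aromatize because C-k and C-q are quaternary.

Step 29
Reactants: 36 bis-enone
Product: 37 bis-epoxy diketone (both oxirane oxygens on the side of the bridging oxygen)
Conditions: t-BuOOH (decane, 6 equiv), 1,5,7-triazabicyclo[4.4.0]dec-5-ene (2.5 equiv), toluene, 0 °C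
Reagents that add atoms: tert-butyl hydroperoxide, CC(C)(C)OO
Why: Twofold Weitz–Scheffer-type nucleophilic epoxidation, in which the peroxide anion adds to each β-carbon from the convex face (anti to the axial aryloxy oxygen on C-k in ring B, anti to the axial ring-A carbon on C-q in ring F) and enolate closure follows, sets all four oxirane carbons.

Step 30
Reactants: 37 bis-epoxy diketone
Product: 38 cis epoxy alcohol of ring F (hydroxyl on the same side as the oxirane oxygen), ring-B ketone kept
Conditions: NaBH4 (1.0 equiv), MeOH/CH2Cl2 1:1, −78 °C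
Reagents that add atoms: none
Why: Chemoselective borohydride reduction should spare the ring-B ketone, deactivated as chelated phenol or phenolate (a vinylogous carboxylate), and reduce the ring-F ketone next to the MOM ether, with hydride entering opposite the oxirane oxygen to give the cis epoxy alcohol.

Step 31
Reactants: 38 cis epoxy alcohol
Product: 39 4-nitrobenzoate with inverted C-c (ester trans to the oxirane oxygen)
Conditions: 4-nitrobenzoic acid, PPh3, DIAD (4 equiv each), THF, 0 °C to rt
Reagents that add atoms: 4-nitrobenzoic acid, O=C(O)c1ccc(cc1)[N+](=O)[O-]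
Why: Mitsunobu inversion by SN2 displacement of the alkoxyphosphonium ion from the face opposite the oxirane sets the final configuration at C-c, and the excess of the stronger acid outcompetes the hindered chelated phenol as nucleophile.

Step 32
Reactants: 39 4-nitrobenzoate
Product: 40 trans epoxy alcohol, MOM ether still on ring E
Conditions: K2CO3 (1.5 equiv), MeOH, 0 °C; aq. NH4Cl
Reagents that add atoms: none
Why: Transesterification of the activated ester is run cold and short so that epoxide migration (Payne rearrangement) does not set in.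

Step 33
Reactants: 40 trans epoxy alcohol MOM ether
Product: 41 target CNP0289684.3 (C-k S, C-q S, ring-F oxirane carbons R and R, C-c S, ring-B oxirane carbons R next to C-k and S next to the ketone)
Conditions: NaHSO4·SiO2, CH2Cl2, rt
Reagents that add atoms: none
Why: Acid-catalysed hydrolysis of the phenolic MOM acetal on a weakly acidic solid support, under which the oxiranes and the ketal, all flanked by electron-withdrawing groups, should resist ionization.

**Compound list**
1 | 3-chloro-4-methoxyphenol | COc1ccc(O)cc1Cl | starting material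
2 | succinic anhydride | O=C1CCC(=O)O1 | starting material
3 | 4-(4-chloro-2-hydroxy-5-methoxyphenyl)-4-oxobutanoic acid | OC(=O)CCC(=O)c1cc(OC)c(Cl)cc1O | intermediate
4 | 4-(4-chloro-2-hydroxy-5-methoxyphenyl)butanoic acid | OC(=O)CCCc1cc(OC)c(Cl)cc1O | intermediate
5 | 7-chloro-5-hydroxy-8-methoxy-3,4-dihydronaphthalen-1(2H)-one | O=C1CCCc2c(O)cc(Cl)c(OC)c12 | intermediate
6 | 7-chloro-5,8-dihydroxy-3,4-dihydronaphthalen-1(2H)-one | O=C1CCCc2c(O)cc(Cl)c(O)c12 | intermediate
7 | 7-chloro-5,8-bis(methoxymethoxy)-3,4-dihydronaphthalen-1(2H)-one | O=C1CCCc2c(OCOC)cc(Cl)c(OCOC)c12 | intermediate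
8 | (1S)-7-chloro-5,8-bis(methoxymethoxy)-1,2,3,4-tetrahydronaphthalen-1-ol | COCOc1cc(Cl)c(OCOC)c2c1CCC[C@@H]2O | intermediate
9 | tert-butyldimethylsilyl ether of 8 | COCOc1cc(Cl)c(OCOC)c2c1CCC[C@@H]2O[Si](C)(C)C(C)(C)C | intermediate
10 | (4S)-4-silyloxy-6-chloro-5,8-bis(methoxymethoxy)tetral-1-one | COCOc1cc(Cl)c(OCOC)c2c1C(=O)CC[C@@H]2O[Si](C)(C)C(C)(C)C | intermediate
11 | (4S)-4-silyloxy-6-chloro-8-hydroxy-5-(methoxymethoxy)tetral-1-one | Oc1cc(Cl)c(OCOC)c2c1C(=O)CC[C@@H]2O[Si](C)(C)C(C)(C)C | intermediate
12 | ethynylmagnesium bromide | C#C[Mg]Br | starting material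
13 | (1S,4S)-ethynyl carbinol | Oc1cc(Cl)c(OCOC)c2c1[C@@](O)(C#C)CC[C@@H]2O[Si](C)(C)C(C)(C)C | intermediate
14 | 4-methoxybenzyl alcohol | COc1ccc(CO)cc1 | starting material
15 | methyl acrylate | C=CC(=O)OC | starting material
16 | methyl 3-[(4-methoxybenzyl)oxy]propanoate | COC(=O)CCOCc1ccc(OC)cc1 | intermediate
17 | N-methoxy-3-[(4-methoxybenzyl)oxy]-N-methylpropanamide | CON(C)C(=O)CCOCc1ccc(OC)cc1 | intermediate
18 | propargyl alcohol | C#CCO | starting material
19 | dilithiated propargyl alcohol | [Li]C#CCO[Li] | intermediate
20 | 6-hydroxy-1-[(4-methoxybenzyl)oxy]hex-4-yn-3-one | OCC#CC(=O)CCOCc1ccc(OC)cc1 | intermediate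
21 | 4,4-dimethoxy-6-[(4-methoxybenzyl)oxy]hex-2-yn-1-ol | OCC#CC(OC)(OC)CCOCc1ccc(OC)cc1 | intermediate
22 | dichlorodiisopropylsilane | CC(C)[Si](Cl)(Cl)C(C)C | starting material
23 | chloro(ethynyl)diisopropylsilane | C#C[Si](Cl)(C(C)C)C(C)C | intermediate
24 | silicon-tethered alkynyl dimethyl ketal | C#C[Si](C(C)C)(C(C)C)OCC#CC(OC)(OC)CCOCc1ccc(OC)cc1 | intermediate
25 | triyne ketal | C#C[Si](C(C)C)(C(C)C)OCC#C[C@@]1(Oc2cc(Cl)c(OCOC)c3c2[C@](C#C)(O1)CC[C@@H]3O[Si](C)(C)C(C)(C)C)CCOCc4ccc(OC)cc4 | intermediate
26 | silicon-bridged arene cycloadduct | CC(C)[Si]1(C(C)C)OCc2c1ccc3c2[C@@]4(Oc5cc(Cl)c(OCOC)c6c5[C@]3(O4)CC[C@@H]6O[Si](C)(C)C(C)(C)C)CCOCc7ccc(OC)cc7 | intermediate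
27 | salicyl alcohol | OCc1c(O)ccc2c1[C@@]3(Oc4cc(Cl)c(OCOC)c5c4[C@]2(O3)CC[C@@H]5O[Si](C)(C)C(C)(C)C)CCOCc6ccc(OC)cc6 | intermediate
28 | chlorinated salicyl alcohol | OCc1c(O)c(Cl)cc2c1[C@@]3(Oc4cc(Cl)c(OCOC)c5c4[C@]2(O3)CC[C@@H]5O[Si](C)(C)C(C)(C)C)CCOCc6ccc(OC)cc6 | intermediate
29 | chlorosalicylaldehyde | O=Cc1c(O)c(Cl)cc2c1[C@@]3(Oc4cc(Cl)c(OCOC)c5c4[C@]2(O3)CC[C@@H]5O[Si](C)(C)C(C)(C)C)CCOCc6ccc(OC)cc6 | intermediate
30 | silyl-protected aldehyde | O=Cc1c(O[Si](C)(C)C(C)(C)C)c(Cl)cc2c1[C@@]3(Oc4cc(Cl)c(OCOC)c5c4[C@]2(O3)CC[C@@H]5O[Si](C)(C)C(C)(C)C)CCOCc6ccc(OC)cc6 | intermediate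
31 | primary alcohol | O=Cc1c(O[Si](C)(C)C(C)(C)C)c(Cl)cc2c1[C@@]3(Oc4cc(Cl)c(OCOC)c5c4[C@]2(O3)CC[C@@H]5O[Si](C)(C)C(C)(C)C)CCO | intermediate
32 | primary iodide | O=Cc1c(O[Si](C)(C)C(C)(C)C)c(Cl)cc2c1[C@@]3(Oc4cc(Cl)c(OCOC)c5c4[C@]2(O3)CC[C@@H]5O[Si](C)(C)C(C)(C)C)CC[I] | intermediate
33 | ring-B carbinol | OC1c2c(O[Si](C)(C)C(C)(C)C)c(Cl)cc3c2[C@@]2(Oc4cc(Cl)c(OCOC)c5c4[C@]3(O2)CC[C@@H]5O[Si](C)(C)C(C)(C)C)CC1 | intermediate
34 | triol | OC1c2c(O)c(Cl)cc3c2[C@@]2(Oc4cc(Cl)c(OCOC)c5c4[C@]3(O2)CC[C@@H]5O)CC1 | intermediate
35 | diketone | O=C1c2c(O)c(Cl)cc3c2[C@@]2(Oc4cc(Cl)c(OCOC)c5c4[C@]3(O2)CCC5=O)CC1 | intermediate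
36 | bis-enone | O=C1c2c(O)c(Cl)cc3c2[C@@]2(Oc4cc(Cl)c(OCOC)c5c4[C@]3(O2)C=CC5=O)C=C1 | intermediate
37 | bis-epoxy diketone | O=C1c2c(O)c(Cl)cc3c2[C@@]2(Oc4cc(Cl)c(OCOC)c5c4[C@]3(O2)[C@@H]2O[C@@H]2C5=O)[C@@H]2O[C@H]12 | intermediate
38 | cis epoxy alcohol | O=C1c2c(O)c(Cl)cc3c2[C@@]2(Oc4cc(Cl)c(OCOC)c5c4[C@]3(O2)[C@@H]2O[C@@H]2[C@@H]5O)[C@@H]2O[C@H]12 | intermediate
39 | inverted 4-nitrobenzoate | O=C1c2c(O)c(Cl)cc3c2[C@@]2(Oc4cc(Cl)c(OCOC)c5c4[C@]3(O2)[C@@H]2O[C@@H]2[C@H]5OC(=O)c6ccc(cc6)[N+](=O)[O-])[C@@H]2O[C@H]12 | intermediate
40 | trans epoxy alcohol MOM ether | O=C1c2c(O)c(Cl)cc3c2[C@@]2(Oc4cc(Cl)c(OCOC)c5c4[C@]3(O2)[C@@H]2O[C@@H]2[C@H]5O)[C@@H]2O[C@H]12 | intermediate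
41 | CNP0289684.3 | O=C1c2c(O)c(Cl)cc3c2[C@@]2(Oc4cc(Cl)c(O)c5c4[C@]3(O2)[C@@H]2O[C@@H]2[C@H]5O)[C@@H]2O[C@H]12 | target

**Total step count:** 33.
**Longest linear sequence:** 27 (steps 1–10 and 17–33).

**The three steps most likely to fail**

**Step 18 (key step).**
- What may go wrong: the oxidative cyclization has to draw two parallel diaxial alkynes into a bridged bicycle, and the third alkyne is flanked by two isopropyl groups. The ring-forming events may therefore become slower than dimerization or oligomerization of the two terminal alkynes on rhodium.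
- Fallback: a smaller temporary tether on another element, a ruthenacycle mechanism, and C–B instead of C–Si oxidation. It sets out from 25. The alkoxy(ethynyl)silane of 25 is cleaved in preference to the hindered secondary silyl ether with pyridine-buffered HF·pyridine in THF at 0 °C to give the diyne alcohol F1. F1 and diisopropyl ethynylboronate exchange one isopropoxy group in ClCH2CH2Cl, and Cp*RuCl(cod) cyclotrimerizes the boron-tethered triyne so formed to the benzoxaborole F2. NaOH/H2O2 then oxidizes the C–B bond, and the route is rejoined at 27.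

**Step 17.**
- What may go wrong: exchange at a fully substituted ketal carbon with a tertiary alcohol is slow. In that time the acid may ionize the tertiary propargylic alcohol (dehydration, Meyer–Schuster rearrangement), loosen the silyl tether, or let the phenol attack the alkyne terminus of the alkynyl oxocarbenium ion.
- Fallback: kinetic silyl-transfer ketalization of the free ynone (Noyori type) in place of equilibrium exchange. It sets out from 13, which is persilylated with Me3SiCl/imidazole to the bis(trimethylsilyl) ether F3, and from 20, which is silylated with 23 and imidazole to the tethered ynone F4. F3 and F4 are combined with catalytic Me3SiOTf in CH2Cl2 at −78 °C. There the carbonyl group is activated far below the temperature at which the tertiary silyl ether ionizes, and no free phenol is present for conjugate addition. Loss of hexamethyldisiloxane leads to 25, where the route is rejoined.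

**Step 8.**
- What may go wrong: poor site selectivity, that is, hydrogen abstraction at the silyloxy-bearing benzylic carbon, or oxidation of the electron-rich arene instead of the CH2 group.
- Fallback: site control by a polar protecting group rather than by conformation. It sets out from 8, which is acetylated (Ac2O, pyridine) to the acetate F5. The carbinol C–H of F5 is deactivated toward electrophilic oxidants, so CrO3/3,5-dimethylpyrazole in CH2Cl2 at −20 °C should oxidize only the CH2 group to the keto acetate F6. K2CO3/MeOH gives the hydroxy ketone F7, and TBSOTf/2,6-lutidine returns to 10.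

**Further compounds**
F1 | step 18 | diyne alcohol | OCC#C[C@@]1(Oc2cc(Cl)c(OCOC)c3c2[C@](C#C)(O1)CC[C@@H]3O[Si](C)(C)C(C)(C)C)CCOCc4ccc(OC)cc4
F2 | step 18 | benzoxaborole | OB1OCc2c1ccc3c2[C@@]4(Oc5cc(Cl)c(OCOC)c6c5[C@]3(O4)CC[C@@H]6O[Si](C)(C)C(C)(C)C)CCOCc7ccc(OC)cc7
F3 | step 17 | bis(trimethylsilyl) ether | C[Si](C)(C)Oc1cc(Cl)c(OCOC)c2c1[C@@](O[Si](C)(C)C)(C#C)CC[C@@H]2O[Si](C)(C)C(C)(C)C
F4 | step 17 | tethered ynone | C#C[Si](C(C)C)(C(C)C)OCC#CC(=O)CCOCc1ccc(OC)cc1
F5 | step 8 | acetate | COCOc1cc(Cl)c(OCOC)c2c1CCC[C@@H]2OC(C)=O
F6 | step 8 | keto acetate | COCOc1cc(Cl)c(OCOC)c2c1C(=O)CC[C@@H]2OC(C)=O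
F7 | step 8 | hydroxy ketone | COCOc1cc(Cl)c(OCOC)c2c1C(=O)CC[C@@H]2O
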